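The route rests on recognising the cis C4–O/C5–O pair beside the C3 methylene of the six-membered ring as the signature of an arene cis-dihydrodiol. Toluene dioxygenase turns bromobenzene, a flat achiral precursor whose single bromine marks the future C3, into the enantiopure cis-dienediol in one operation, making both C–O bonds and both stereocentres. Bromine steers osmylation to C1=C6 and is then reduced off; every later centre is relayed from C4/C5: O6 (and a temporary O1) anti to the acetonide, an α-epoxide at C2–C3, and C7 added to the C1 ketone anti to both flanking C–O bonds. Epoxide reduction at C3, C2 oxidation and two benzoylations finish the target.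

Key step: step 1

Remark (convention and one assumption): ring atoms carry the target numbering throughout — C1 quaternary carbinol, C2 ketone, C3 CH2, C4/C5/C6 carbinols, C7 the exocyclic CH2; β is the ring face of O4 and O5, α the opposite face; TBS = tert-butyldimethylsilyl. The recombinant whole-cell biocatalyst is treated as a reagent.

Step 1
Reactants: 1 bromobenzene
Product: 2 (1S,2S)-3-bromocyclohexa-3,5-diene-1,2-diol
Conditions: E. coli JM109(pDTG601) whole cells expressing toluene dioxygenase, IPTG, glucose feed, air, pH 7 buffer, 30 °C; EtOAc extraction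
Reagents that add atoms: dioxygen, O=O
Why: The reduced Rieske cluster feeds electrons to the mononuclear non-haem iron, which binds O2 and transfers both oxygen atoms to the same face of the C2=C3 π bond of the bound arene (C4 and C5 of the target; C–O bonds only, no ring is closed), dearomatising it to the cis-dienediol. The closest known reaction type is the whole-cell arene cis-dihydroxylation of monosubstituted benzenes, of which halobenzenes are standard substrates. Both new stereocentres are set by the enzyme pocket, which seats the bromine so that oxygen enters at the ortho and meta carbons from one face, giving the 1S,2S diol, i.e. 4R,5R in the target once bromine is mapped onto C3. The step needs 2,3-regioselectivity, a single enantiomer and arrest at the diol: the first two are secured by the lone bromine substituent that orients the ring in the active site, the last by a host that lacks the cis-diol dehydrogenase, so the diol is not rearomatised to the catechol.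

Step 2
Reactants: 2 (1S,2S)-3-bromocyclohexa-3,5-diene-1,2-diol
Product: 3 (3aS,7aS)-4-bromo-2,2-dimethyl-3a,7a-dihydro-1,3-benzodioxole (4β,5β-acetonide of 2)
Conditions: Me2C(OMe)2, p-TsOH (cat.), acetone, 0 °C → rt; used without storage
Reagents that add atoms: 2,2-dimethoxypropane, COC(C)(C)OC
Why: Acid-catalysed transketalisation (acetonide formation) ties the cis C4/C5 diol into a dioxolane without touching either stereocentre, which blocks the β face and prevents dehydrative rearomatisation.

Step 3
Reactants: 3 (3aS,7aS)-4-bromo-2,2-dimethyl-3a,7a-dihydro-1,3-benzodioxole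
Product: 4 (3aS,4R,5R,7aS)-7-bromo-2,2-dimethyl-3a,4,5,7a-tetrahydro-1,3-benzodioxole-4,5-diol (3-bromo-4β,5β-isopropylidenedioxycyclohex-2-ene-1α,6α-diol)
Conditions: OsO4 (2 mol %), NMO, acetone/H2O, rt
Reagents that add atoms: osmium tetroxide (catalytic oxygen carrier), O=[Os](=O)(=O)=O; N-methylmorpholine N-oxide, C[N+]1([O-])CCOCC1; water, O
Why: Upjohn dihydroxylation should occur at the more electron-rich, unbrominated C1=C6 bond and from the α face, anti to the dioxolane, which sets C6 (final) and C1 (provisional) together as the 1α,6α-diol.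

Step 4
Reactants: 4 3-bromo-4β,5β-isopropylidenedioxycyclohex-2-ene-1α,6α-diol
Product: 5 4β,5β-(isopropylidenedioxy)cyclohex-2-ene-1α,6α-diol
Conditions: Bu3SnH, AIBN (cat.), toluene, 85 °C
Reagents that add atoms: none
Why: Radical-chain hydrodehalogenation (the stannyl radical abstracts the vinylic bromine and the σ-vinyl radical takes hydrogen from Sn–H) clears C3 now that the C1/C6 diol carries the asymmetry; no stereocentre is touched.

Step 5
Reactants: 5 4β,5β-(isopropylidenedioxy)cyclohex-2-ene-1α,6α-diol
Product: 6 6α-hydroxy-4β,5β-(isopropylidenedioxy)cyclohex-2-en-1-one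
Conditions: 4-acetamido-TEMPO (2.2 equiv), p-TsOH·H2O (2.2 equiv), CH2Cl2, 0 °C
Reagents that add atoms: none
Why: Oxoammonium oxidation: the bulky N-oxoammonium salt formed by acid-promoted disproportionation of the nitroxide should take hydride only from the allylic C1 carbinol and leave the C6 hydroxyl, which is flanked by two oxygenated carbons; C1 is deliberately made trigonal while C4, C5 and C6 are untouched.

Step 6
Reactants: 6 6α-hydroxy-4β,5β-(isopropylidenedioxy)cyclohex-2-en-1-one
Product: 7 6α-(tert-butyldimethylsilyloxy)-4β,5β-(isopropylidenedioxy)cyclohex-2-en-1-one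
Conditions: TBSCl, imidazole, DMF, rt
Reagents that add atoms: tert-butyldimethylsilyl chloride, CC(C)(C)[Si](C)(C)Cl
Why: Imidazole-mediated silyl ether formation caps the only free hydroxyl under weakly basic conditions, giving a non-chelating, bulky α-face substituent next to the ketone; no stereocentre changes.

Step 7
Reactants: 7 6α-(tert-butyldimethylsilyloxy)-4β,5β-(isopropylidenedioxy)cyclohex-2-en-1-one
Product: 8 2α,3α-epoxy-6α-(tert-butyldimethylsilyloxy)-4β,5β-(isopropylidenedioxy)cyclohexan-1-one
Conditions: 30 % H2O2, Triton B (cat.), THF, 0 °C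
Reagents that add atoms: hydrogen peroxide, OO
Why: Weitz–Scheffer nucleophilic epoxidation: hydroperoxide should add to C3 anti to the neighbouring C4–O bond and the dioxolane, and the enolate then closes onto oxygen, so the oxirane (new centres C2 and C3) forms on the α face and delivers the future C2 oxygen.

Step 8
Reactants: 8 2α,3α-epoxy-6α-(tert-butyldimethylsilyloxy)-4β,5β-(isopropylidenedioxy)cyclohexan-1-one; 9 (chloromethyl)(isopropoxy)dimethylsilane
Product: 12 2α,3α-epoxy-1β-(hydroxymethyl)-6α-(tert-butyldimethylsilyloxy)-4β,5β-(isopropylidenedioxy)cyclohexan-1α-ol, via Grignard reagent 10 (not isolated), via silane adduct 11 (not isolated)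
Conditions: 9, Mg, THF, rt; then 8, THF, −78 → 0 °C; then KF, KHCO3, 30 % H2O2, THF/MeOH, rt
Reagents that add atoms: (chloromethyl)(isopropoxy)dimethylsilane (compound 9), CC(C)O[Si](C)(C)CCl; hydrogen peroxide, OO
Why: Grignard 1,2-addition of the silylmethyl hydroxymethyl-anion equivalent followed by Tamao–Fleming oxidation of the C–Si bond; C1 is set because both α-carbons hold their C–O bond on the α face (oxirane at C2, silyloxy at C6), so the nucleophile should enter from the β face (Felkin–Anh, anti to the epoxide), placing C7 β and the C1 hydroxyl α, cis to O6.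

Step 9
Reactants: 12 2α,3α-epoxy-1β-(hydroxymethyl)-6α-(tert-butyldimethylsilyloxy)-4β,5β-(isopropylidenedioxy)cyclohexan-1α-ol
Product: 13 1β-(hydroxymethyl)-6α-(tert-butyldimethylsilyloxy)-4β,5β-(isopropylidenedioxy)cyclohexane-1α,2α-diol
Conditions: LiBH4, Ti(OiPr)4, THF, 0 °C → rt
Reagents that add atoms: none
Why: Titanium-mediated reductive opening of a 2,3-epoxy alcohol: with the C1 alkoxide and the cis oxirane held on titanium, hydride should attack the distal carbon C3 in an SN2 sense (C2 is in addition neopentyl), so C3 becomes CH2 and C2 keeps its α oxygen, whose configuration is erased in step 11.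

Step 10
Reactants: 13 1β-(hydroxymethyl)-6α-(tert-butyldimethylsilyloxy)-4β,5β-(isopropylidenedioxy)cyclohexane-1α,2α-diol; 14 benzoyl chloride
Product: 15 [1α,2α-dihydroxy-6α-(tert-butyldimethylsilyloxy)-4β,5β-(isopropylidenedioxy)cyclohexyl]methyl benzoate
Conditions: BzCl (1.05 equiv), pyridine, CH2Cl2, −40 → −20 °C
Reagents that add atoms: benzoyl chloride (compound 14), O=C(Cl)c1ccccc1
Why: Pyridine-mediated O-acylation under kinetic control: the primary C7 hydroxyl should react far faster than the neopentyl secondary C2 and the tertiary C1 hydroxyls; no stereocentre is formed.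

Step 11
Reactants: 15 [1α,2α-dihydroxy-6α-(tert-butyldimethylsilyloxy)-4β,5β-(isopropylidenedioxy)cyclohexyl]methyl benzoate
Product: 16 [1α-hydroxy-2-oxo-6α-(tert-butyldimethylsilyloxy)-4β,5β-(isopropylidenedioxy)cyclohexyl]methyl benzoate
Conditions: Dess–Martin periodinane, NaHCO3, CH2Cl2, rt
Reagents that add atoms: none
Why: Dess–Martin oxidation converts the only secondary carbinol (C2) into the ketone under non-basic conditions, so the β-alkoxy ketone should not eliminate and the tertiary alcohol, ester, silyl ether and acetonide survive.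

Step 12
Reactants: 16 [1α-hydroxy-2-oxo-6α-(tert-butyldimethylsilyloxy)-4β,5β-(isopropylidenedioxy)cyclohexyl]methyl benzoate
Product: 17 [1α,4β,5β-trihydroxy-2-oxo-6α-(tert-butyldimethylsilyloxy)cyclohexyl]methyl benzoate
Conditions: AcOH/H2O (4:1), 35 °C
Reagents that add atoms: none
Why: Acid-catalysed acetal hydrolysis should cleave the cis-fused dioxolane under conditions mild enough to leave the hindered secondary silyl ether, the benzoate and the β-hydroxy ketone intact; C4 and C5 are unchanged.

Step 13
Reactants: 17 [1α,4β,5β-trihydroxy-2-oxo-6α-(tert-butyldimethylsilyloxy)cyclohexyl]methyl benzoate; 14 benzoyl chloride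
Product: 18 [5β-(benzoyloxy)-1α,4β-dihydroxy-2-oxo-6α-(tert-butyldimethylsilyloxy)cyclohexyl]methyl benzoate
Conditions: BzCl (1.1 equiv), 2-aminoethyl diphenylborinate (10 mol %), iPr2NEt, MeCN, rt
Reagents that add atoms: benzoyl chloride (compound 14), O=C(Cl)c1ccccc1
Why: Borinic-acid-catalysed regioselective acylation of a cis-1,2-diol: the borinate of the O4/O5 pair should be acylated at its equatorial oxygen, which is O5 in the preferred chair (C7, O5 and O6 equatorial, O4 axial), while the tertiary C1 hydroxyl is inert; no new stereocentre.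

Step 14
Reactants: 18 [5β-(benzoyloxy)-1α,4β-dihydroxy-2-oxo-6α-(tert-butyldimethylsilyloxy)cyclohexyl]methyl benzoate
Product: 19 [(1S,4R,5R,6S)-5-(benzoyloxy)-1,4,6-trihydroxy-2-oxocyclohexyl]methyl benzoate (target, CNP0127041.1)
Conditions: HF·pyridine, THF/pyridine, 0 °C → rt
Reagents that add atoms: none
Why: Fluoride-mediated desilylation under mildly acidic conditions should free the C6 hydroxyl without benzoate migration or β-elimination of the C4 hydroxyl.

Compound list
1 | bromobenzene | Brc1ccccc1 | starting material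
2 | (1S,2S)-3-bromocyclohexa-3,5-diene-1,2-diol | C1=C(Br)[C@@H](O)[C@@H](O)C=C1 | intermediate
3 | (3aS,7aS)-4-bromo-2,2-dimethyl-3a,7a-dihydro-1,3-benzodioxole | C1=C(Br)[C@H]2OC(C)(C)O[C@H]2C=C1 | intermediate
4 | (3aS,4R,5R,7aS)-7-bromo-2,2-dimethyl-3a,4,5,7a-tetrahydro-1,3-benzodioxole-4,5-diol | C1=C(Br)[C@H]2OC(C)(C)O[C@H]2[C@H](O)[C@@H]1O | intermediate
5 | 4β,5β-(isopropylidenedioxy)cyclohex-2-ene-1α,6α-diol | C1=C[C@H]2OC(C)(C)O[C@H]2[C@H](O)[C@@H]1O | intermediate
6 | 6α-hydroxy-4β,5β-(isopropylidenedioxy)cyclohex-2-en-1-one | O=C1C=C[C@H]2OC(C)(C)O[C@H]2[C@@H]1O | intermediate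
7 | 6α-(tert-butyldimethylsilyloxy)-4β,5β-(isopropylidenedioxy)cyclohex-2-en-1-one | O=C1C=C[C@H]2OC(C)(C)O[C@H]2[C@@H]1O[Si](C)(C)C(C)(C)C | intermediate
8 | 2α,3α-epoxy-6α-(tert-butyldimethylsilyloxy)-4β,5β-(isopropylidenedioxy)cyclohexan-1-one | O=C1[C@@H]2O[C@@H]2[C@H]3OC(C)(C)O[C@H]3[C@@H]1O[Si](C)(C)C(C)(C)C | intermediate
9 | (chloromethyl)(isopropoxy)dimethylsilane | CC(C)O[Si](C)(C)CCl | starting material
10 | [(isopropoxydimethylsilyl)methyl]magnesium chloride | CC(C)O[Si](C)(C)C[Mg]Cl | intermediate
11 | 2α,3α-epoxy-1β-[(isopropoxydimethylsilyl)methyl]-6α-(tert-butyldimethylsilyloxy)-4β,5β-(isopropylidenedioxy)cyclohexan-1α-ol (magnesium alkoxide in the flask) | CC(C)O[Si](C)(C)C[C@@]1(O)[C@@H]2O[C@@H]2[C@H]3OC(C)(C)O[C@H]3[C@@H]1O[Si](C)(C)C(C)(C)C | intermediate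
12 | 2α,3α-epoxy-1β-(hydroxymethyl)-6α-(tert-butyldimethylsilyloxy)-4β,5β-(isopropylidenedioxy)cyclohexan-1α-ol | OC[C@@]1(O)[C@@H]2O[C@@H]2[C@H]3OC(C)(C)O[C@H]3[C@@H]1O[Si](C)(C)C(C)(C)C | intermediate
13 | 1β-(hydroxymethyl)-6α-(tert-butyldimethylsilyloxy)-4β,5β-(isopropylidenedioxy)cyclohexane-1α,2α-diol | OC[C@@]1(O)[C@H](O)C[C@H]2OC(C)(C)O[C@H]2[C@@H]1O[Si](C)(C)C(C)(C)C | intermediate
14 | benzoyl chloride | O=C(Cl)c1ccccc1 | starting material
15 | [1α,2α-dihydroxy-6α-(tert-butyldimethylsilyloxy)-4β,5β-(isopropylidenedioxy)cyclohexyl]methyl benzoate | O=C(OC[C@@]1(O)[C@H](O)C[C@H]2OC(C)(C)O[C@H]2[C@@H]1O[Si](C)(C)C(C)(C)C)c1ccccc1 | intermediate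
16 | [1α-hydroxy-2-oxo-6α-(tert-butyldimethylsilyloxy)-4β,5β-(isopropylidenedioxy)cyclohexyl]methyl benzoate | O=C(OC[C@@]1(O)C(=O)C[C@H]2OC(C)(C)O[C@H]2[C@@H]1O[Si](C)(C)C(C)(C)C)c1ccccc1 | intermediate
17 | [1α,4β,5β-trihydroxy-2-oxo-6α-(tert-butyldimethylsilyloxy)cyclohexyl]methyl benzoate | O=C(OC[C@@]1(O)C(=O)C[C@@H](O)[C@@H](O)[C@@H]1O[Si](C)(C)C(C)(C)C)c1ccccc1 | intermediate
18 | [5β-(benzoyloxy)-1α,4β-dihydroxy-2-oxo-6α-(tert-butyldimethylsilyloxy)cyclohexyl]methyl benzoate | O=C(OC[C@@]1(O)C(=O)C[C@@H](O)[C@@H](OC(=O)c2ccccc2)[C@@H]1O[Si](C)(C)C(C)(C)C)c1ccccc1 | intermediate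
19 | [(1S,4R,5R,6S)-5-(benzoyloxy)-1,4,6-trihydroxy-2-oxocyclohexyl]methyl benzoate | O=C(OC[C@@]1(O)C(=O)C[C@@H](O)[C@@H](OC(=O)c2ccccc2)[C@@H]1O)c1ccccc1 | target

Total step count: 14. Longest linear sequence: 14 steps (bromobenzene 1 to target 19; the organomagnesium reagent is made in the flask within step 8).

Steps most likely to fail

1. Step 9 (reductive epoxide opening). What may go wrong: loss of regiocontrol, with hydride entering at C2 instead of C3 (for instance by internal delivery from the C7 alkoxide), or Lewis-acid-induced rearrangement of the tertiary epoxy alcohol. Fallback, setting out from 12 and coming back at 13: the oxirane is opened with sodium phenylselenide (PhSeSePh, NaBH4, EtOH). This large, soft nucleophile should attack C3 anti to the oxygen and avoid the neopentyl C2, giving the hydroxy selenide 3β-(phenylselanyl)-1β-(hydroxymethyl)-6α-(tert-butyldimethylsilyloxy)-4β,5β-(isopropylidenedioxy)cyclohexane-1α,2α-diol F3. Homolytic C–Se cleavage with Bu3SnH/AIBN in toluene then leaves C3 as CH2 and returns triol 13.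

2. Step 7 (nucleophilic epoxidation). What may go wrong: base-induced enolisation toward C6 followed by β-elimination of the C5 oxygen and aromatisation, in competition with conjugate addition of hydroperoxide. Fallback, setting out from 7 and coming back at 12: the C1–C7 bond is made before the oxirane. Grignard reagent 10 is added to enone 7 (THF, −78 °C; 1,2-addition anti to the C6 silyloxy group) to give the silane adduct 1β-[(isopropoxydimethylsilyl)methyl]-6α-(tert-butyldimethylsilyloxy)-4β,5β-(isopropylidenedioxy)cyclohex-2-en-1α-ol F1, which is oxidised in the same flask (KF, KHCO3, H2O2) to the allylic diol 1β-(hydroxymethyl)-6α-(tert-butyldimethylsilyloxy)-4β,5β-(isopropylidenedioxy)cyclohex-2-en-1α-ol F2. Hydroxyl-directed epoxidation (VO(acac)2, t-BuOOH, CH2Cl2) should then deliver oxygen to C2=C3 on the α face, syn to the tertiary allylic hydroxyl and anti to the acetonide, giving 12 without any basic peroxide. The addition is here controlled by the C6 substituent alone.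

3. Step 13 (regioselective benzoylation). What may go wrong: slow or unselective acylation because the equatorial C5 hydroxyl is crowded by the neighbouring silyl ether, so that O4 competes. Fallback, setting out from 17 and coming back at 19: the silyl ether is removed first (HF·pyridine, THF) to give the tetraol monobenzoate [1α,4β,5β,6α-tetrahydroxy-2-oxocyclohexyl]methyl benzoate F4. This is benzoylated under tin mediation (Me2SnCl2 cat., iPr2NEt, BzCl, THF, rt). In the 4,5,6-triol the stannylene should bridge the cis O4/O5 pair and activate the equatorial O5 (the pattern of O-3 in galactosides), while O6 is neopentyl and the C1 hydroxyl tertiary, so the target 19 should form directly.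

Further compounds
F1 | step 7 | 1β-[(isopropoxydimethylsilyl)methyl]-6α-(tert-butyldimethylsilyloxy)-4β,5β-(isopropylidenedioxy)cyclohex-2-en-1α-ol | CC(C)O[Si](C)(C)C[C@@]1(O)C=C[C@H]2OC(C)(C)O[C@H]2[C@@H]1O[Si](C)(C)C(C)(C)C
F2 | step 7 | 1β-(hydroxymethyl)-6α-(tert-butyldimethylsilyloxy)-4β,5β-(isopropylidenedioxy)cyclohex-2-en-1α-ol | OC[C@@]1(O)C=C[C@H]2OC(C)(C)O[C@H]2[C@@H]1O[Si](C)(C)C(C)(C)C
F3 | step 9 | 3β-(phenylselanyl)-1β-(hydroxymethyl)-6α-(tert-butyldimethylsilyloxy)-4β,5β-(isopropylidenedioxy)cyclohexane-1α,2α-diol | OC[C@@]1(O)[C@H](O)[C@@H]([Se]c2ccccc2)[C@H]3OC(C)(C)O[C@H]3[C@@H]1O[Si](C)(C)C(C)(C)C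
F4 | step 13 | [1α,4β,5β,6α-tetrahydroxy-2-oxocyclohexyl]methyl benzoate | O=C(OC[C@@]1(O)C(=O)C[C@@H](O)[C@@H](O)[C@@H]1O)c1ccccc1
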